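The closed, stirred vessel held a racemate, a single-handed free catalyst, protic impurity and a solid reagent that started undissolved.

| flask | left-handed substrate | right-handed substrate | protic impurity | solid reagent | free catalyst | remark | time |
|---|---|---|---|---|---|---|---|
| midnight | 0.065 M | 0.065 M | 0.065 M | 2 equiv | 5 mol% | run made earlier |  |
| spring | 0.26 M | 0.26 M | 0.065 M | 2 equiv | 5 mol% | run made earlier |  |
| south-east | 0.13 M | 0.13 M | 0.0650 M | 2.00 equiv | 5 mol% |  | 2.0 d |
| south-west | 0.13 M | 0.13 M | 0.0650 M | 2.00 equiv | 5 mol% |  | 0.60 d |

| run | time / h | left-handed product / % | right-handed product / % | left-handed substrate / % |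
|---|---|---|---|---|
| midnight | 2.50 | 0 | 0 | 50.2 |
| midnight | 4.00 | 0.5 | 0 | 49.4 |
| midnight | 5.00 | 0 | 0 | 49.9 |
| midnight | 8.00 | 0.3 | 0 | 49.8 |
| midnight | 12.0 | 0.5 | 0.9 | 49.9 |
| midnight | 20.0 | 1.4 | 0.3 | 49.1 |
| midnight | 30.0 | 1.5 | 1.2 | 48.0 |
| spring | 4.00 | 0.1 | 0.5 | 50.1 |
| spring | 8.00 | 1.4 | 1.0 | 48.4 |
| spring | 12.0 | 1.8 | 1.0 | 48.4 |
| spring | 15.0 | 2.0 | 1.9 | 47.8 |
| spring | 20.0 | 3.8 | 1.8 | 46.6 |
| spring | 25.0 | 4.2 | 1.8 | 46.2 |
| spring | 30.0 | 4.6 | 2.2 | 45.7 |

(standard deviation of a reading: 0.3 percentage points)

- free catalyst is single-handed; left-handed substrate and right-handed substrate are mirror images of each other, charged as a racemate, each of them at the stated concentration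
- solid, in amounts per volume of the solution: solid reagent
- at the start none of the solid reagent is in solution
- an excess is below zero if the other one leads

1. which of the two ends with the higher excess of left-handed product over right-handed product in the product ("neither" if they lie within 2 percentage points) (south-east / south-west / neither)
2. excess of left-handed product over right-handed product in the product at the end, south-east
3. excess of left-handed product over right-handed product in the product at the end, south-west

I divided the rate to left-handed product by the rate to right-handed product, so time dropped out, and any lag with it. While the substrates stay nearly equal fractions of the charge, that ratio is the selectivity factor. Spring at 30.0 h bracketed the excess in the product from above at 44.1 % and from below at 26.5 %, moving each reading one scatter apart. I tightened this by adding up the last 3 spring readings: those of left-handed product add to 12.6 % and those of right-handed product to 5.80 %, which are sums of readings and not amounts in the flask. So the excess in the product, left minus right over their sum, read 37.0 %, between 31.3 % and 42.6 % when each sum was moved by its own scatter. I committed to that reading for both flasks, and so to neither.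

The forecast also said neither, but with 28.5 % for south-east and 30 % for south-west, below my lower bound. Its ground for the tie was that “With s≈2, ee falls only about 1–2 points by 8% conversion”.

The flasks gave 35.0 % in south-east and 35.7 % in south-west, so neither, both inside the bracket.

    coupling partner + free catalyst + right-handed substrate → free catalyst + right-handed product (k = 16.0 M⁻² h⁻¹)
    coupling partner + protic impurity → quenched reagent (k = 1.90 M⁻¹ h⁻¹)
    coupling partner + free catalyst + left-handed substrate → free catalyst + left-handed product (k = 34.0 M⁻² h⁻¹)
    solid reagent ⇌ coupling partner, rate k4*(cs4 - [coupling partner]) while solid is left; crystals form when [coupling partner] > cs4 (solubility = 36.0 mM, k = 0.110 h⁻¹)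
    free catalyst → spent catalyst (k = 0.0290 h⁻¹)

A neighbour, the same flask as south-east but with 2.00 equiv of protic impurity instead of 0.5, made 1.98 % left-handed and 0.944 % right-handed product by 2.00 d, and its excess was 35.5 %, close to my reading. South-east had not come to rest at 2.00 d: it held 4.36 % left-handed and 2.10 % right-handed product, with 24.9 % of its catalyst still free. By 20.0 d these stood at 6.98 % and 3.41 %, with free catalyst at 0 %. The product added over that stretch carried an excess of 33.2 %, lower than the 35.0 % of the product already made but above the lower bound of the bracket round my reading of 37.0 %, and the whole product in south-east then had an excess of 34.3 %.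

Readings and results were generated by integration with made-up constants; noise was put on by code.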